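All constants are made up; what happens was integrated by code.

- Early in this flask, solid Q had just met the solution and nothing was dissolved. I wanted to know what would stand at the end of the run.

Q 20 mM; time 50 s

    E ⇌ Z (K1 = 160, k1 = 0.055 s⁻¹)
    E ⇌ J (K2 = 0.39, k2 = 0.13 s⁻¹)
    2 E → E2 (k3 = 0.0011 M⁻¹ s⁻¹)
    Q ⇌ E, rate k4*(cs4 - [E]) while solid is left; crystals form when [E] > cs4 (cs4 = 13 mM, k4 = 0.041 s⁻¹)

* why nothing more happens at 50 s, or that something still does (for what has run out or reacted, a solid counts together with what of it has only dissolved) (all of Q has reacted / forward and back rates have come level / it is still moving)
* part of the Q that has turned into other species by 50 s (what has only dissolved does not count)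
* amount of J at 50 s, in percent of the Q charged
* amount of Z at 50 s, in percent of the Q charged
* amount of E at 50 s, in percent of the Q charged

- percent here means Q units held: one E2 counts as two
- where a step has two of a species, its rate is k times that concentration squared, and two are used at each turn
- Q is a solid; its amount is given per volume of the solution
- at the start none of Q is in solution
- what has only dissolved of Q counts as not reacted
- E means what is dissolved; the solid is not counted in it
- the reaction counts as stopped when no species that holds the Q changes by six tenths of a point or more over the second half of the time
- run time (flask): 50 s

- In the first instants E was near zero, so Q dissolved at its full pace of 0.533 mM s⁻¹.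
- J followed E, because the relaxation half-life of that pair, 1.50 s, is shorter than the run. So I held J at 0.39 times E, and the two filled as one pool.
- I dropped the return from Z, since its constant of 3.44 × 10⁻⁴ s⁻¹ is far smaller than 0.055 s⁻¹. I dropped E2 too, since even at the solubility its rate per E, 2.86 × 10⁻⁵ s⁻¹, is far smaller than 0.055 s⁻¹.
- In the middle, dissolving slowed as E rose, while the drain into Z grew. Setting the two equal gave 5.55 mM, or 27.8% of the charge.
- I carried this as the plateau level: the level of E at which Q feeds E as fast as Z draws it off. It is a quasi-steady state.
- The pool approached the plateau at 0.0691 s⁻¹, a half-time of 10.0 s, which is shorter than the run.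
- At the end of the run I reckoned E at 26.9%, J at 10.5% and Z at 54.9%. That left Q at 7.70%, so I expected the flask to be still moving.
- The forecast said: it is still moving, with conversion 65.2% (range 63.5% to 67%), J 10.4%, Z 54.9% and E 26.9%. Its grounds included this: “E settles near 5.4 mM, well below the solubility”. That settling figure differs from my 5.55 mM.
- The simulation of this flask gave: it is still moving, with conversion 65.2%, J 10.4%, Z 54.8% and E 26.9%, and Q stood at 7.92%.
- In this flask, with each step taken net, E was made 1.05 times as fast as it was used at 50.0 s, a smaller lead than the 1.29 at 21.9 s. At 50.0 s E stood 0.90 percentage points under my plateau level of 27.8%. For the same charge read at 20 s, the plateau curve gave E 20.8%, and that flask held 20.7%.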